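The constants of this system were unknown to me, so I reckoned from the two earlier runs.

| flask | E | remark | time |
|---|---|---|---|
| south | 10 mM | run made earlier |  |
| west | 40 mM | run made earlier |  |
| flask | 20 mM |  | 5.0 d |

- south (time / d: E / %, L / %): 0.833: 0, 25; 1.67: 0, 23; 2.50: 0, 26; 3.00: 0, 22; 4.00: 0, 20; 5.00: 0, 22
- west (time / d: E / %, L / %): 0.333: 0, 3; 1.04: 2, 5; 1.67: 0, 8; 2.50: 0, 7; 4.00: 1, 6; 5.00: 1, 8

(scatter of a reading: 2 percentage points)

- the state of affairs at 5.0 d: stopped, and by what, or still going (forward and back rates have come level / all of E has reacted / it is still moving)
- share of the E used up at 5.0 d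
- L at 5.0 d, in percent of the E charged

- the reaction counts as stopped when no species that holds the E changes by six tenths of a point or more over the second half of the time

In the south and west runs E read 0 % and 1 % at 5.00 d, inside the scatter of 2 percentage points, so I took E in the flask to be consumed by 5.0 d. I then put L in mM: the south mean gave 2.30 mM and the west readings from 1.67 d on gave 2.90 mM, with charges of 10 mM and 40 mM.

So I compared rates at one moment, supposing L made in proportion to [E] and lost in proportion to [E][L]. Their ratio is then free of [E] and equals [L]b/[L], where [L]b, the balance level, is the pseudo-steady [L] at which making and loss of L are equal, read here from the west run. As [L] climbs, the ratio drifts toward unity. Setting [L] in the flask equal to [L]b, whatever the charge, gave my first estimate of L, 14.5 % of its charge.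

The weak link was that equal level, since the south reading of L stood lower than the west one. So I let the gap to [L]b shrink exponentially with the E charged, by a factor e per charge c; the south run set c at 6.35 mM. The flask's charge is larger than c, which gave 2.78 mM, or 13.9 % of its charge.

The forecast gave a different L from mine: all of E has reacted, conversion 100 %, L 13 %, noting that “L then stays flat, with no drift and no sign of E returning”.

    Q → G (k = 1.90 × 10⁻⁴ s⁻¹)
    Q → L (k = 5.60 × 10⁻⁴ s⁻¹)
    E + L → J (k = 0.0260 M⁻¹ s⁻¹)
    E ⇌ Q (K = 0.160, k = 3.40 × 10⁻⁴ s⁻¹)

In the flask at 5.0 d, all of E has reacted: conversion 100 %, L 13.0 %, which is 2.60 mM against my 2.78 mM, and the forecast stood within its margins. The L of the flask moved by 5 points with E at 13.7 mM or 33.3 mM, the time held. The neighbouring flask, charged with 5.0 mM of E, lies below c, and the same reckoning gives 1.58 mM, or 31.6 % of its charge. At 5.0 d that neighbouring flask held E at 0 % and L at 35.2 %.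

The data come from a simulation with made-up constants.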